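- You want to know how the rate of Q + E → G answers to each partner and how far an E-rich flask gets, so the question is which concentration sets the order.

in all of them: L 0.0150 M

| run | Q | E | G | time |
|---|---|---|---|---|
| west | 0.300 M | 0.330 M |  |  |
| south-west | 0.120 M | 0.150 M |  |  |
| north-east | 0.450 M | 0.330 M |  |  |
| north-west | 0.300 M | 0.330 M | 0.150 M |  |
| south-east | 0.300 M | 0.830 M |  | 9.5 h |

| run | time / h | [G] / M |
|---|---|---|
| west run | 0.42 | 0.0198 |
| west run | 1.3 | 0.0608 |
| west run | 2.4 | 0.1059 |
| west run | 3.9 | 0.1512 |
| west run | 5.5 | 0.1917 |
| west run | 7.4 | 0.2236 |
| west run | 9.5 | 0.2505 |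
| south-west run | 0.42 | 0.0063 |
| south-west run | 1.3 | 0.0246 |
| south-west run | 2.4 | 0.0418 |
| south-west run | 3.9 | 0.0642 |
| south-west run | 5.5 | 0.0785 |
| south-west run | 7.4 | 0.0934 |
| south-west run | 9.5 | 0.1042 |
| north-east run | 0.42 | 0.0233 |
| north-east run | 1.3 | 0.0737 |
| north-east run | 2.4 | 0.1231 |
| north-east run | 3.9 | 0.1801 |
| north-east run | 5.5 | 0.2253 |
| north-east run | 7.4 | 0.2622 |
| north-east run | 9.5 | 0.2895 |
| north-west run | 0.42 | 0.1684 |
| north-west run | 1.3 | 0.2110 |
| north-west run | 2.4 | 0.2525 |
| north-west run | 3.9 | 0.3027 |
| north-west run | 5.5 | 0.3396 |
| north-west run | 7.4 | 0.3738 |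
| north-west run | 9.5 | 0.4001 |

(scatter of a reading: 9 × 10⁻⁴ M)

1. how the opening rate goes with [E] round the charge of the west run: the exponent of the rate at two percent of Q gone to G
2. how the opening rate goes with [Q] round the charge of the west run: the exponent of the rate at two percent of Q gone to G (one fixed amount of G, the same in the runs compared)
3. the south-west run starts with 0.180 M less of Q and of E than the west run, and with no G. Compared where both hold the same amount of Q, once fifteen percent of what the south-west run was charged with has turned into G, is the south-west run faster, slower or alike (within a tenth)?
4. G in the south-east run at 9.5 h, as a share of the Q charged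

- Overall: Q + E -> G, with L as catalyst.
- Constant volume, constant temperature.
- "The second partner" is E.
- An order is taken over about fifteen percent of the charge, up and down.

- The north-west run, charged with G, has made 0.250 M of new G at 9.5 h, and the west run 0.2505 M, so I read the rate as a function of Q and E with no effect of G.
- My working form treats the two partners as resistances in series. The time spent is the E time multiplied by ln(E charged / E left), plus the Q time multiplied by ln(Q charged / Q left).
- The last readings of the west and north-east runs give an E time of 3.17 h and a Q time of 2.77 h.
- At two percent of Q gone in the west run, the E time times [Q] over the Q time times [E] gives 1.04. Call this the balance, the E resistance as a multiple of the Q resistance.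
- The order in E is the balance over one plus the balance, and the order in Q is one over that sum, so I expect 0.510 and 0.490.
- To test whether this is enough, take the south-west run, which the fit never saw: the rule puts its 0.1042 M of G at 9.37 h, against 9.5 h on the clock.
- E exceeds Q by 0.0300 M in the west run and 0.0300 M in the south-west run, so at equal Q they hold equal E and the same balance, and I expect them alike.
- Q is the limiting reagent of the south-east run, at 0.300 M against 0.830 M of E. Setting E at its lowest possible value, one pass of the rule gives 94.6%.
- The forecast gives orders of 0.5 in E and 0.5 in Q, alike, and 94.3%, which differs a little from my yield: “the two terms are about equal, so each order is about 0.5”.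
- The flask gives 0.52 in E, 0.51 in Q, alike, and 95.0%.

    L + Q → Xo + J (36.72 M⁻¹ h⁻¹)
    Xo + E → G + L (32.18 M⁻¹ h⁻¹)
    L + Gy → Qa

- In these steps the balance is k1[Q] over k2[E], which holds no L. Gy takes a third of L into Qa, and because of that capture the apparent order in L reads 1.4 rather than 0.84, yet the order in E stands at 0.52 without that capture, as it does with it. In the south-east run at 9.5 h, the balance read from the two times has fallen from 1.04 in the west run to 0.0316, so L + Q is the rate-limiting step and the tail is pseudo-first-order in Q. Without the capture, that yield is 99.1% rather than 95.0%.

All runs were generated by integration for an exercise, noise included.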